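**Retrosynthetic overview**

1. Target 23 ⇐ (key step) acid-triggered closure of the pyran ring through O1–C8a with re-aromatisation of the benzo ring, from quinone bisketal 21 ⇐ anodic methoxylation of open ketone 20.
2. Enabling feature: the para methoxy-bearing carbons C5 and C8 of the benzo ring C4a–C8a (with the C7 methoxy next to C8) let this ring be stored as its quinone bisketal. Loss of methoxide from C5 puts positive charge on C8a, six atoms from the ketone oxygen O1, and the C8 ketal beside C8a supplies the methanol whose loss restores the arene with all three methoxy groups in place.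
3. 20 ⇐ SN1 benzylation of a silyl enol ether (C3–C4 bond, sets C4 from both carbinol epimers) ⇐ aryllithium addition (C4–C4a bond) to the 1β-formyl eudesmane epoxide 14.
4. 14 ⇐ epoxidation of decalin aldehyde 13 ⇐ intramolecular Diels–Alder reaction of the acyclic (E)-trienal 12, built in five steps from (R)-limonene oxide.
5. Ring order: both carbocycles of the decalin together (step 6); the pyran ring last (step 12), the benzo ring being bought and only dearomatised (step 11) and re-aromatised (step 12).

Key step: step 12

Remark: eudesmane locants are used for the decalin (C1–C10, C14 on C10, C15 on C4, isopropenyl on C7, β = face of the C10 methyl). Chromene locants (O1, C2, C3, C4, C4a, C5–C8, C8a) are used for the flavene part and for the corresponding atoms of its open precursors.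
Remark: commercial (R)-limonene oxide is a cis/trans mixture; both isomers are assumed to converge in step 1.

**Route**

Step 1
Reactants: 1 (4R)-limonene 1,2-oxide (cis/trans mixture)
Product: 3 (3R)-6-oxo-3-(prop-1-en-2-yl)heptanal, via limonene-1,2-diol 2 (not isolated)
Conditions: H5IO6 (1.1 equiv), THF/H2O, 0 to 23 °C
Reagents that add atoms: water, O
Why: Acidic hydrolysis of either epoxide isomer to the 1,2-diol and periodate glycol cleavage (Malaprade reaction) should converge on one keto aldehyde, the C4 centre of limonene (the future C7) being untouched.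

Step 2
Reactants: 3 (3R)-6-oxo-3-(prop-1-en-2-yl)heptanal; 4 2-(triphenyl-λ5-phosphanylidene)propanal
Product: 5 (2E,5R)-2-methyl-8-oxo-5-(prop-1-en-2-yl)non-2-enal
Conditions: toluene, 80 °C
Reagents that add atoms: none
Why: The Wittig reaction of this stabilised ylide should take the aldehyde and leave the methyl ketone, and should give the (E)-2-methyl enal (future C4=C5).

Step 3
Reactants: 5 (2E,5R)-2-methyl-8-oxo-5-(prop-1-en-2-yl)non-2-enal; 6 methyltriphenylphosphonium bromide
Product: 8 (5R,7E)-8-methyl-5-(prop-1-en-2-yl)deca-7,9-dien-2-one, via methylidenetriphenylphosphorane 7 (not isolated)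
Conditions: 6, KN(SiMe3)2, THF, 0 °C; then 5 (1.0 equiv), −78 to 0 °C
Reagents that add atoms: none
Why: Wittig methylenation at low temperature should take the conjugated aldehyde in preference to the methyl ketone and complete the (E)-2-methyl-1,3-diene without touching the existing alkene geometry.

Step 4
Reactants: 8 (5R,7E)-8-methyl-5-(prop-1-en-2-yl)deca-7,9-dien-2-one; 9 diethyl {2-[methoxy(methyl)amino]-2-oxoethyl}phosphonate
Product: 11 (2E,6R,8E)-N-methoxy-N,3,9-trimethyl-6-(prop-1-en-2-yl)undeca-2,8,10-trienamide, via sodium phosphonate carbanion 10 (not isolated)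
Conditions: NaH, THF, 0 to 65 °C; chromatographic removal of the minor (2Z)-isomer
Reagents that add atoms: none
Why: The Horner–Wadsworth–Emmons olefination of the methyl ketone should favour the (E)-enamide (acyl group trans to the chain), which is the geometry the later cycloaddition needs.

Step 5
Reactants: 11 (2E,6R,8E)-N-methoxy-N,3,9-trimethyl-6-(prop-1-en-2-yl)undeca-2,8,10-trienamide
Product: 12 (2E,6R,8E)-3,9-dimethyl-6-(prop-1-en-2-yl)undeca-2,8,10-trienal
Conditions: iBu2AlH (1.2 equiv), THF, −78 °C; aqueous potassium sodium tartrate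
Reagents that add atoms: none
Why: Partial reduction of the N-methoxy-N-methylamide should stop at a chelated hemiaminal that releases the (E)-enal only on work-up, so over-reduction and E/Z leakage are avoided.

Step 6
Reactants: 12 (2E,6R,8E)-3,9-dimethyl-6-(prop-1-en-2-yl)undeca-2,8,10-trienal
Product: 13 1β-formyleudesma-3,11-diene (trans-decalin, 5α-H, 10β-methyl, 7β-isopropenyl)
Conditions: Me2AlCl (20 mol %), CH2Cl2, −78 to −20 °C
Reagents that add atoms: none
Why: The Lewis-acid-catalysed intramolecular Diels–Alder reaction should pass through the endo (formyl) transition state with a chair-like tether carrying the isopropenyl group equatorially, which gives the trans ring fusion; the E enal geometry places CHO cis to the C10 methyl (1β), and the C7 centre fixes the absolute sense at C1, C5 and C10.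

Step 7
Reactants: 13 1β-formyleudesma-3,11-diene
Product: 14 3α,4α-epoxy-1β-formyleudesm-11-ene
Conditions: dimethyldioxirane (1.05 equiv), acetone, −20 °C
Reagents that add atoms: dimethyldioxirane, CC1(C)OO1
Why: Dioxirane epoxidation should prefer the electron-richer trisubstituted C3=C4 alkene over the isopropenyl group, should spare the aldehyde under neutral conditions, and should come from the α-face, anti to the axial C10 methyl.

Step 8
Reactants: 14 3α,4α-epoxy-1β-formyleudesm-11-ene; 15 1-bromo-2,4,5-trimethoxybenzene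
Product: 17 (3α,4α-epoxyeudesm-11-en-1β-yl)(2,4,5-trimethoxyphenyl)methanol (both carbinol epimers), via (2,4,5-trimethoxyphenyl)lithium 16 (not isolated)
Conditions: 15, n-BuLi, THF, −78 °C; then 14, −78 °C; H2O
Reagents that add atoms: none
Why: Bromine–lithium exchange gives the aryllithium, whose 1,2-addition to the aldehyde at −78 °C should not touch the trisubstituted epoxide; the carbinol configuration is irrelevant because it is erased by ionisation in step 10.

Step 9
Reactants: 17 (3α,4α-epoxyeudesm-11-en-1β-yl)(2,4,5-trimethoxyphenyl)methanol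
Product: 18 1β-[hydroxy(2,4,5-trimethoxyphenyl)methyl]eudesm-11-en-4α-ol (both carbinol epimers)
Conditions: LiAlH4 (3 equiv), THF, 0 to 60 °C; H2O, aqueous NaOH
Reagents that add atoms: none
Why: Hydride reduction of the epoxide by SN2 attack at the secondary C3 (steric approach control, since C4 is fully substituted and its β-face is screened by the C10 methyl) should leave oxygen α on C4, giving the equatorial 4α-ol with the axial 4β-methyl.

Step 10
Reactants: 18 1β-[hydroxy(2,4,5-trimethoxyphenyl)methyl]eudesm-11-en-4α-ol; 19 trimethyl[(1-phenylethenyl)oxy]silane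
Product: 20 (3S)-3-(4α-hydroxyeudesm-11-en-1β-yl)-1-phenyl-3-(2,4,5-trimethoxyphenyl)propan-1-one
Conditions: 19 (3 equiv), Bi(OTf)3 (5 mol %), CH2Cl2/MeNO2, −40 to −20 °C; aqueous NaHCO3
Reagents that add atoms: none
Why: In this SN1 benzylation of a silyl enol ether (Mukaiyama-type alkylation) both carbinol epimers ionise to the same methoxy-stabilised benzylic cation, which should be captured on the face anti to the quaternary C10 in the conformer that holds the C1–H in the arene plane (1,3-allylic strain), setting the C4 centre of the target stereoconvergently.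

Step 11
Reactants: 20 (3S)-3-(4α-hydroxyeudesm-11-en-1β-yl)-1-phenyl-3-(2,4,5-trimethoxyphenyl)propan-1-one
Product: 21 (3S)-3-(4α-hydroxyeudesm-11-en-1β-yl)-3-(3,3,4,6,6-pentamethoxycyclohexa-1,4-dien-1-yl)-1-phenylpropan-1-one
Conditions: anodic oxidation, Pt anode and Pt cathode, undivided cell, constant current (about 2.5 F per mol), 1% KOH in MeOH, 0 °C; filtration through basic Al2O3
Reagents that add atoms: methanol, CO
Why: Anodic methoxylation of a 1,4-dimethoxyarene in basic methanol (quinone bisketal formation) should add methoxide at the para methoxy-bearing carbons C5 and C8 of the trimethoxyarene, the most easily oxidised π system present; the basic medium keeps the acid-labile bisketal intact and should leave the ketone, the isolated alkene and the C4 centre untouched.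

Step 12
Reactants: 21 (3S)-3-(4α-hydroxyeudesm-11-en-1β-yl)-3-(3,3,4,6,6-pentamethoxycyclohexa-1,4-dien-1-yl)-1-phenylpropan-1-one
Product: 23 1β-[(4R)-5,7,8-trimethoxy-2-phenyl-4H-chromen-4-yl]eudesm-11-en-4α-ol, via dihydrochromene ketal 22 (not isolated)
Conditions: camphor-10-sulfonic acid (10 mol %), 4 Å molecular sieves, CH2Cl2 (0.01 M), −20 to 23 °C; then Et3N
Reagents that add atoms: none
Why: Proposed new method: the acid should ionise the C5 ketal to a cyclohexadienyl cation whose charge sits on C5, C7 and C8a, the ketone oxygen O1 adds to C8a, loss of H-3 from the resulting 2-phenyl oxocarbenium ion gives the enol ether 22, and ionisation of the C8 ketal followed by loss of H-8a then restores the arene and gives 23 with all three methoxy groups in place and no redox or methylation step left. The closest known reaction type is the acid-promoted addition of nucleophiles to quinone bisketals and monoketals with loss of methanol, which gives substituted hydroquinone ethers (for example 1,2,4-trimethoxybenzene from benzoquinone bisketal in acidic methanol); new is a ketone carbonyl oxygen as the internal nucleophile. The pyran ring closes in the 6-endo-trig mode (O1 onto C8a of the C4a–C8a bond), and the benzo ring is not closed but re-aromatised. No new stereocentre remains, since C8a of 22 becomes trigonal again, and the C4 centre set in step 10 is carried through because C4a bears no charge in the C5-derived cation. The step needs ionisation at C5 before C8 and capture at C8a: the C7 methoxy stabilises only the C5-derived cation, C7 is blocked and methanol return there is reversible, O1 can reach only C8a in a six-membered closure, and the sieves and high dilution should hold back capture by released methanol and intermolecular arylation.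

**Compound list**

1 | (4R)-limonene 1,2-oxide, cis/trans mixture | CC12OC1C[C@@H](CC2)C(C)=C | starting material
2 | (4R)-1-methyl-4-(prop-1-en-2-yl)cyclohexane-1,2-diol, diastereomer mixture | CC1(O)C(O)C[C@@H](CC1)C(C)=C | intermediate
3 | (3R)-6-oxo-3-(prop-1-en-2-yl)heptanal | O=CC[C@@H](CCC(C)=O)C(C)=C | intermediate
4 | 2-(triphenyl-λ5-phosphanylidene)propanal | CC(C=O)=P(c1ccccc1)(c1ccccc1)c1ccccc1 | starting material
5 | (2E,5R)-2-methyl-8-oxo-5-(prop-1-en-2-yl)non-2-enal | O=C/C(C)=C/C[C@@H](CCC(C)=O)C(C)=C | intermediate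
6 | methyltriphenylphosphonium bromide | C[P+](c1ccccc1)(c1ccccc1)c1ccccc1.[Br-] | starting material
7 | methylidenetriphenylphosphorane | C=P(c1ccccc1)(c1ccccc1)c1ccccc1 | intermediate
8 | (5R,7E)-8-methyl-5-(prop-1-en-2-yl)deca-7,9-dien-2-one | C=C/C(C)=C/C[C@@H](CCC(C)=O)C(C)=C | intermediate
9 | diethyl {2-[methoxy(methyl)amino]-2-oxoethyl}phosphonate | CCOP(=O)(CC(=O)N(C)OC)OCC | starting material
10 | sodium salt of the carbanion of 9 | [Na+].CCOP(=O)([CH-]C(=O)N(C)OC)OCC | intermediate
11 | (2E,6R,8E)-N-methoxy-N,3,9-trimethyl-6-(prop-1-en-2-yl)undeca-2,8,10-trienamide | C=C/C(C)=C/C[C@@H](CC/C(C)=C/C(=O)N(C)OC)C(C)=C | intermediate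
12 | (2E,6R,8E)-3,9-dimethyl-6-(prop-1-en-2-yl)undeca-2,8,10-trienal | C=C/C(C)=C/C[C@@H](CC/C(C)=C/C=O)C(C)=C | intermediate
13 | 1β-formyleudesma-3,11-diene (5α-H, 10β-methyl, 7β-isopropenyl) | C=C(C)[C@@H]1CC[C@]2(C)[C@@H](C1)C(C)=CC[C@H]2C=O | intermediate
14 | 3α,4α-epoxy-1β-formyleudesm-11-ene | C=C(C)[C@@H]1CC[C@]2(C)[C@@H](C1)[C@]3(C)O[C@@H]3C[C@H]2C=O | intermediate
15 | 1-bromo-2,4,5-trimethoxybenzene | COc1cc(OC)c(OC)cc1Br | starting material
16 | (2,4,5-trimethoxyphenyl)lithium | [Li]c1cc(OC)c(OC)cc1OC | intermediate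
17 | (3α,4α-epoxyeudesm-11-en-1β-yl)(2,4,5-trimethoxyphenyl)methanol, both carbinol epimers | C=C(C)[C@@H]1CC[C@]2(C)[C@@H](C1)[C@]3(C)O[C@@H]3C[C@H]2C(O)c1cc(OC)c(OC)cc1OC | intermediate
18 | 1β-[hydroxy(2,4,5-trimethoxyphenyl)methyl]eudesm-11-en-4α-ol, both carbinol epimers | C=C(C)[C@@H]1CC[C@]2(C)[C@@H](C1)[C@](C)(O)CC[C@H]2C(O)c1cc(OC)c(OC)cc1OC | intermediate
19 | trimethyl[(1-phenylethenyl)oxy]silane | C=C(O[Si](C)(C)C)c1ccccc1 | starting material
20 | (3S)-3-(4α-hydroxyeudesm-11-en-1β-yl)-1-phenyl-3-(2,4,5-trimethoxyphenyl)propan-1-one | C=C(C)[C@@H]1CC[C@]2(C)[C@@H](C1)[C@](C)(O)CC[C@H]2[C@H](CC(=O)c1ccccc1)c1cc(OC)c(OC)cc1OC | intermediate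
21 | (3S)-3-(4α-hydroxyeudesm-11-en-1β-yl)-3-(3,3,4,6,6-pentamethoxycyclohexa-1,4-dien-1-yl)-1-phenylpropan-1-one | C=C(C)[C@@H]1CC[C@]2(C)[C@@H](C1)[C@](C)(O)CC[C@H]2[C@H](CC(=O)c1ccccc1)C1=CC(OC)(OC)C(OC)=CC1(OC)OC | intermediate
22 | (4R)-4-(4α-hydroxyeudesm-11-en-1β-yl)-5,7,8,8-tetramethoxy-2-phenyl-8,8a-dihydro-4H-chromene, either C8a epimer | C=C(C)[C@@H]1CC[C@]2(C)[C@@H](C1)[C@](C)(O)CC[C@H]2[C@@H]1C=C(c2ccccc2)OC2C1=C(OC)C=C(OC)C2(OC)OC | intermediate
23 | 1β-[(4R)-5,7,8-trimethoxy-2-phenyl-4H-chromen-4-yl]eudesm-11-en-4α-ol | C=C(C)[C@@H]1CC[C@]2(C)[C@@H](C1)[C@](C)(O)CC[C@H]2[C@@H]1C=C(c2ccccc2)Oc2c(OC)c(OC)cc(OC)c21 | target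

**Step count and risks**

Total step count: 12. Longest linear sequence: 12 steps (from 1); all other starting materials enter as purchased reagents.

Steps most likely to fail:

1. Step 12 (Proposed new method). What may go wrong: the cation may be captured by released methanol or by traces of water in place of O1, ionisation may start at C8 and lead to spiro capture at C4a or to loss of H-4 with erosion of the C4 configuration, or the acid may dehydrate the tertiary alcohol. Fallback (known chemistry; sets out from 20, rejoins at 23): 20 is oxidised with (NH4)2Ce(NO3)6 (2.2 equiv, MeCN/H2O, 0 °C), an oxidative demethylation of the para pair C5/C8, to give the methoxyquinone F1. 1,4-Addition of hydrogen bromide from pyridinium bromide (CH2Cl2/MeCN, 0 °C) should place bromine on C8a, the only unsubstituted enone β-carbon that is not deactivated by the methoxy group, to give the bromohydroquinone F2. This is O-methylated at once (Me2SO4, K2CO3, acetone, under argon) to the aryl bromide F3. An Ullmann-type copper-catalysed intramolecular O-arylation of the ketone enolate (CuI, 1,10-phenanthroline, Cs2CO3, toluene, 100 °C) then forms the same O1–C8a bond at the arene level and gives 23.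

2. Step 10. What may go wrong: insufficient facial discrimination in the capture of the planar benzylic cation, or loss of the cation by elimination toward C1. Fallback (sets out from 14, rejoins at 20): the bond order at C4 is inverted and the centre is set under catalyst control. A Horner–Wadsworth–Emmons reaction of 14 with diethyl (2-oxo-2-phenylethyl)phosphonate (LiCl, iPr2NEt, MeCN) gives the (E)-enone F4. A Hayashi–Miyaura conjugate addition of (2,4,5-trimethoxyphenyl)boronic acid (Rh(acac)(C2H4)2, the BINAP enantiomer that delivers the 3S ketone, dioxane/H2O, 60 °C) gives the epoxy ketone F5. LiAlH4 opens the epoxide as in step 9 and reduces the ketone, giving the diol F6, and MnO2 (CH2Cl2) re-oxidises only the benzylic carbinol to return 20.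

3. Step 9. What may go wrong: hydride may be delivered to the tertiary C4 in the stereoelectronically preferred trans-diaxial mode, or the opening at C3 may be too slow. Fallback (sets out from 17, rejoins at 18): the epoxide is opened with sodium benzeneselenolate (PhSeSePh, NaBH4, EtOH, 60 °C), a soft nucleophile that cannot attack the fully substituted C4, to give the hydroxy selenide F7. The C–Se bond is then reduced homolytically (Bu3SnH, AIBN, toluene, 80 °C) to give 18.

Further compounds
F1 | step 12 | 2-[(1S)-1-(4α-hydroxyeudesm-11-en-1β-yl)-3-oxo-3-phenylpropyl]-5-methoxy-1,4-benzoquinone | C=C(C)[C@@H]1CC[C@]2(C)[C@@H](C1)[C@](C)(O)CC[C@H]2[C@H](CC(=O)c1ccccc1)C1=CC(=O)C(OC)=CC1=O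
F2 | step 12 | (3S)-3-(2-bromo-3,6-dihydroxy-4-methoxyphenyl)-3-(4α-hydroxyeudesm-11-en-1β-yl)-1-phenylpropan-1-one | C=C(C)[C@@H]1CC[C@]2(C)[C@@H](C1)[C@](C)(O)CC[C@H]2[C@H](CC(=O)c1ccccc1)c1c(Br)c(O)c(OC)cc1O
F3 | step 12 | (3S)-3-(2-bromo-3,4,6-trimethoxyphenyl)-3-(4α-hydroxyeudesm-11-en-1β-yl)-1-phenylpropan-1-one | C=C(C)[C@@H]1CC[C@]2(C)[C@@H](C1)[C@](C)(O)CC[C@H]2[C@H](CC(=O)c1ccccc1)c1c(Br)c(OC)c(OC)cc1OC
F4 | step 10 | (2E)-3-(3α,4α-epoxyeudesm-11-en-1β-yl)-1-phenylprop-2-en-1-one | C=C(C)[C@@H]1CC[C@]2(C)[C@@H](C1)[C@]3(C)O[C@@H]3C[C@H]2/C=C/C(=O)c1ccccc1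
F5 | step 10 | (3S)-3-(3α,4α-epoxyeudesm-11-en-1β-yl)-1-phenyl-3-(2,4,5-trimethoxyphenyl)propan-1-one | C=C(C)[C@@H]1CC[C@]2(C)[C@@H](C1)[C@]3(C)O[C@@H]3C[C@H]2[C@H](CC(=O)c1ccccc1)c1cc(OC)c(OC)cc1OC
F6 | step 10 | (3S)-3-(4α-hydroxyeudesm-11-en-1β-yl)-1-phenyl-3-(2,4,5-trimethoxyphenyl)propan-1-ol, both C1 carbinol epimers | C=C(C)[C@@H]1CC[C@]2(C)[C@@H](C1)[C@](C)(O)CC[C@H]2[C@H](CC(O)c1ccccc1)c1cc(OC)c(OC)cc1OC
F7 | step 9 | [4α-hydroxy-3β-(phenylselanyl)eudesm-11-en-1β-yl](2,4,5-trimethoxyphenyl)methanol, both carbinol epimers | C=C(C)[C@@H]1CC[C@]2(C)[C@@H](C1)[C@](C)(O)[C@@H]([Se]c3ccccc3)C[C@H]2C(O)c1cc(OC)c(OC)cc1OC
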